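## The problem

Target 17 is a 3,4-dihydroisocoumarin. A resorcinol ring A (free hydroxyls at C6 and C8) is fused to a δ-lactone ring B (C1 carbonyl, O2, C3, C4, C4a, C8a). C3 carries an unbranched eleven-carbon chain (C1′ to C11′) with a hydroxyl at C6′.

There are two stereocentres, C3 (R) and C6′ (S). Six bonds separate them, so neither can direct the other. Each must be set by a reagent or a catalyst; C6′ is most simply bought in as a resolved terminal epoxide.

The skeleton has no quaternary carbon and no ring-fusion stereochemistry. The real tasks are to join arene and chain at C4–C4a, to place the lactone oxygen on C3 in the correct sense, and to keep the sequence short.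

Three groups need care:
- The lactone is opened by strong nucleophiles. While C3 is still allylic it can also be ionised by zerovalent palladium or hydrogenolysed over palladium metal.
- The resorcinol must be masked, and the masks must come off without a Lewis acid strong enough to substitute at C6′.
- The C6′ hydroxyl is a competing nucleophile and must be capped.

The enabling feature is that C3 is an oxygen-bearing carbon between the benzylic C4 and the chain carbon C1′. The terminal C=C of a 1,3-diene can therefore supply C4 and C3. An aryl group adds to C4, the ortho-carboxylate closes ring B onto C3 of the resulting allyl unit, and C1′=C2′ is left as a double bond that is later hydrogenated.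

## Retrosynthesis

**17 from 16.** Only three O–benzyl bonds are cut, freeing the two phenols and the C6′ alcohol from tribenzyl ether 16. Benzyl was chosen over methyl and silyl ethers because the last step is then a neutral hydrogenolysis. Demethylation with BBr3 would put the C6′ oxygen, as a silyl ether or borate, in a medium known to convert such groups into bromides. The forward step must cleave two aryl and one secondary alkyl benzyl ether and leave the lactone alone; the C3–O bond of 16 is homobenzylic, not benzylic or allylic, so this is a reasonable demand.

**16 from 15.** The C1′=C2′ double bond is reintroduced, giving alkenyl lactone 15. This makes C3 allylic, which the ring-forming step requires. The forward hydrogenation must not break the allylic C3–O bond, so a homogeneous rhodium catalyst is preferred to palladium metal. No bond at C3 changes; the descriptor goes from (S) in 15 to (R) in 16 only because the priority of the chain drops.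

**15 from 4 and 14.** C4–C4a and O2–C3 are cut together, giving bromo acid 4 and diene 14. Two narrower cuts were weighed:
- Cutting O2–C3 alone (lactonisation of a hydroxy acid) leaves the homobenzylic carbinol to be made separately.
- Cutting C1–C8a (late carbonylation) leaves an arene that must be functionalised after the chain is attached.

The double cut joins two fragments of similar size, closes ring B and sets C3 in one operation, and both fragments contain only one functional handle each. The forward reaction must give aryl addition at the diene terminus, carboxylate attack at C3 rather than C2′, and facial control by a chiral ligand.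

**14 from 11 and 12.** The internal double bond of the diene (C1′=C2′ of the target) is cut, giving aldehyde 11 and allyldiphenylphosphine oxide 12. This removes the only element of geometry from the chain fragment. The olefination must be (E)-selective, because the geometry of 14 is tied to the sense of induction in the annulation.

**11 from 9, 8, 6 and 7.** The aldehyde is traced to the terminal alkene of benzyl ether 9, 9 to alcohol 8, and 8 is cut at C4′–C5′ into (S)-epoxide 6 and butenyl Grignard reagent 7. A four-carbon alkenyl nucleophile was preferred to a masked-aldehyde nucleophile because the alkene survives benzylation and is unmasked by ozonolysis without acid. The epoxide opening must occur at the unsubstituted carbon only, so that C6′ is never touched. Epoxide 6 comes from racemic 5 by hydrolytic kinetic resolution.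

**4 from 3 and 1.** The C1–C8a bond is cut: acid 4 comes from aldehyde 3, and 3 from the symmetrical aryl bromide 1 by electrophilic formylation. The formylation must go next to bromine and not between the two benzyloxy groups.

## Roads not taken

**Alternative 1:** The chain is cut at C1′–C2′ and C4′–C5′, with a propyne unit as linchpin between two epoxides. In the forward step 1,3-dilithiopropyne A3 opens (S)-2-(3,5-dimethoxybenzyl)oxirane A2 through its propargylic carbon. The remaining acetylide then opens epoxide 6 under boron Lewis-acid activation, giving (2R,8S)-1-(3,5-dimethoxyphenyl)tridec-5-yne-2,8-diol A1 in one pot.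
- Merits: three components are joined at once, and both stereocentres come from resolved epoxides. In stereochemical security at C3 this road is better than the chosen plan, which relies on a catalyst.
- Weak points: the dianion must react first at its propargylic carbon and not as an allenyl or acetylide nucleophile, and two different epoxides must be consumed in strict order. A1 still lacks the C1 carbonyl, so alkyne saturation, ortho-functionalisation of the arene beside two free hydroxyls, lactonisation and Lewis-acidic demethylation all follow. A2 needs its own enantioselective preparation.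
- Comparison: the chosen plan offers ring B, the C1 carbonyl and fragment union in one step, with a neutral end game. Its fallback borrows the epoxide logic of this road if catalyst control fails.

**Alternative 2:** Ring A is cut at C4a–C5 and C8–C8a and built by cycloaddition. Methyl (5R,11S)-5,11-bis(tert-butyldimethylsilyloxy)hexadec-2-ynoate A6 and 5,5-dimethyl-1,3-bis(trimethylsilyloxy)cyclohexa-1,3-diene A5 undergo a thermal [4+2] addition. The bicyclic adduct expels its gem-dimethyl two-carbon bridge as a gaseous alkene and gives methyl 2-[(2R,8S)-2,8-bis(tert-butyldimethylsilyloxy)tridecyl]-4,6-bis(trimethylsilyloxy)benzoate A4.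
- Merits: the polarity of the diene fixes the positions of ester, oxygens and chain without ambiguity. The phenols appear as labile silyl ethers, and lactonisation should follow desilylation. The end game is as mild as that of the chosen plan and needs no asymmetric catalysis at a late stage.
- Weak points: a β-alkyl ynoate is a sluggish dienophile, so the step needs high temperature. A6, with sixteen carbons and both stereocentres, must be assembled linearly before any ring exists. A resorcinol ring that can be bought is being constructed.
- Comparison: the chosen plan is convergent, buys ring A, and its hydrogenolysis is equally gentle.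

**Alternative 3:** Ring A is cut at C4a–C8a and formed by a biomimetic aldol condensation. Mild carbonate or amine base enolises 6-[(6R,12S)-6,12-bis(tert-butyldimethylsilyloxy)-2,4-dioxoheptadecyl]-2,2-dimethyl-4H-1,3-dioxin-4-one A8. The dioxinone carbon attacks the distal ketone, and dehydration gives 5-[(2R,8S)-2,8-bis(tert-butyldimethylsilyloxy)tridecyl]-7-hydroxy-2,2-dimethyl-4H-benzo[d][1,3]dioxin-4-one A7.
- Merits: conditions are near neutral. The resorcylate emerges masked as an acetonide that the C3 hydroxyl can open after desilylation to close the lactone, so no phenol protecting group has to be removed. In this respect it is better than the chosen plan.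
- Weak points: A8 is a sensitive triketide that needs a multistep C-acylation. Its C4a ketone has a silyloxy group in the β-position, which invites E1cB elimination under the aromatising base. The chain with both stereocentres again has to be built linearly first.
- Comparison: the chosen plan is shorter and uses two stable, separately made fragments, at the price of one benzyl-ether hydrogenolysis.

Key step: step 8

Assumption: the enantiomer of ligand L* that gives (S)-15 in step 8 cannot be predicted on paper and is to be assigned by a screen on a simple 1-alkylbuta-1,3-diene; the route is written for that enantiomer.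

## Route

Step 1
Reactants: 1 1,3-bis(benzyloxy)-5-bromobenzene
Product: 3 2,4-bis(benzyloxy)-6-bromobenzaldehyde, via aryl iminium chloride 2 (not isolated)
Conditions: POCl3, DMF, 0 °C → 80 °C; aq NaOAc
Reagents that add atoms: N,N-dimethylformamide, CN(C)C=O; water, O
Why: Vilsmeier–Haack formylation; the chloroiminium ion should attack para to one benzyloxy group and next to bromine, because the position between the two benzyloxy groups is shielded on both sides, and hydrolysis of iminium 2 gives the aldehyde.

Step 2
Reactants: 3 2,4-bis(benzyloxy)-6-bromobenzaldehyde
Product: 4 2,4-bis(benzyloxy)-6-bromobenzoic acid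
Conditions: NaClO2, NaH2PO4, 2-methyl-2-butene, t-BuOH/THF/H2O, rt
Reagents that add atoms: sodium chlorite, [Na+].[O-]Cl=O
Why: Pinnick oxidation; chlorous acid oxidises the aldehyde without touching the bromide or the benzyl ethers, and the alkene scavenger removes hypochlorous acid before it can chlorinate the electron-rich ring.

Step 3
Reactants: 5 rac-2-pentyloxirane
Product: 6 (S)-2-pentyloxirane
Conditions: (S,S)-(salen)Co(OAc) (0.5 mol %), H2O (0.55 equiv), neat, 0 °C → rt; distillation
Reagents that add atoms: none
Why: Jacobsen hydrolytic kinetic resolution with the trivalent cobalt complex of salen (N,N′-bis(3,5-di-tert-butylsalicylidene)cyclohexane-1,2-diamine dianion); the catalyst enantiomer that hydrolyses the (R)-epoxide is used, so the (S)-epoxide is left and distilled from the diol, which fixes C6′ of the target.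

Step 4
Reactants: 6 (S)-2-pentyloxirane; 7 but-3-en-1-ylmagnesium bromide
Product: 8 (S)-undec-1-en-6-ol
Conditions: CuI (10 mol %), THF, −30 °C → 0 °C; aq NH4Cl
Reagents that add atoms: none
Why: Copper-catalysed Grignard opening of a terminal epoxide by SN2 attack at the unsubstituted carbon; the C–O bond at the stereocentre is not involved, so the (S) configuration is kept.

Step 5
Reactants: 8 (S)-undec-1-en-6-ol
Product: 9 (S)-[(undec-1-en-6-yloxy)methyl]benzene
Conditions: NaH, BnBr, n-Bu4NI (cat.), THF/DMF, 0 °C → rt
Reagents that add atoms: benzyl bromide, BrCc1ccccc1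
Why: Williamson ether synthesis; the benzyl ether keeps the C6′ oxygen from acting as a nucleophile in step 8 and is removed together with the phenol benzyl ethers in step 10.

Step 6
Reactants: 9 (S)-[(undec-1-en-6-yloxy)methyl]benzene
Product: 11 (S)-5-(benzyloxy)decanal, via ozonide 10 (not isolated)
Conditions: O3, CH2Cl2, −78 °C (Sudan red 7B end point); PPh3, −78 °C → rt
Reagents that add atoms: ozone, [O-][O+]=O
Why: Ozonolysis with reductive work-up; the terminal alkene reacts much faster than the benzyl ether, the indicator prevents over-exposure, and PPh3 reduces ozonide 10 to the aldehyde under neutral conditions.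

Step 7
Reactants: 11 (S)-5-(benzyloxy)decanal; 12 allyldiphenylphosphine oxide
Product: 14 (S,E)-8-(benzyloxy)trideca-1,3-diene, via lithium alkoxide adduct 13 (not isolated)
Conditions: 12, n-BuLi, THF/HMPA, −78 °C; then 11, −78 °C → rt
Reagents that add atoms: none
Why: Horner–Wittig olefination; in THF/HMPA the lithiated allylphosphine oxide adds through its α-carbon and adduct 13 loses lithium diphenylphosphinate by syn elimination on warming, a combination known to give (E)-1,3-dienes from aliphatic aldehydes, while the benzyl ether and the remote stereocentre are inert to the base.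

Step 8
Reactants: 4 2,4-bis(benzyloxy)-6-bromobenzoic acid; 14 (S,E)-8-(benzyloxy)trideca-1,3-diene
Product: 15 (S)-6,8-bis(benzyloxy)-3-[(S,E)-6-(benzyloxy)undec-1-en-1-yl]isochroman-1-one
Conditions: Pd(OAc)2 (5 mol %), chiral sulfinamide monophosphine L* (Sadphos type, 12 mol %), K3PO4, 1,4-dioxane, 80 °C
Reagents that add atoms: none
Why: Proposed new method: the closest known reactions are the palladium-catalysed heteroannulation of 1,3-dienes by ortho-halobenzoic acids, which gives racemic 3-vinyl-3,4-dihydroisocoumarins, and the enantioselective Heck/Tsuji–Trost annulations of ortho-halophenols and ortho-haloanilines with 1,3-dienes; the enantioselective version with a carboxylate as ring-closing nucleophile is the extrapolation. Zerovalent palladium, formed in the flask from Pd(OAc)2 and the phosphine, inserts into the C–Br bond of the potassium salt of 4, and the aryl group migrates to the unsubstituted diene terminus (C4 of the product), which forms C4–C4a and leaves a syn,syn-π-allylpalladium unit over C3, C1′ and C2′. The neighbouring carboxylate then attacks the allyl terminus C3 and closes ring B by a 6-exo closure that forms O2–C3; attack at C2′ would need an eight-membered ring and is not expected. C3 is under catalyst control: the chiral ligand selects the face of the terminal double bond to which the aryl–palladium bond adds, the π-allyl unit inherits that face, and C–O bond formation transfers it to C3, while the C6′ centre six bonds away has no influence. The step needs aryl addition at the diene terminus (secured by the monosubstituted diene and by allyl stabilisation), ring closure in preference to β-hydride elimination (secured by the tethered, already deprotonated carboxylate) and a capped C6′ oxygen (the benzyl ether, since a free hydroxyl could attack C2′ and close a tetrahydropyran). The (E) geometry of 14 matters, because a (Z)-diene would enter as an anti-allyl complex whose syn/anti isomerisation inverts the sense at C3.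

Step 9
Reactants: 15 (S)-6,8-bis(benzyloxy)-3-[(S,E)-6-(benzyloxy)undec-1-en-1-yl]isochroman-1-one
Product: 16 (R)-6,8-bis(benzyloxy)-3-[(S)-6-(benzyloxy)undecyl]isochroman-1-one
Conditions: H2 (1 atm), RhCl(PPh3)3 (10 mol %), toluene/EtOH, rt
Reagents that add atoms: none
Why: Homogeneous hydrogenation with RhCl(PPh3)3 should saturate the disubstituted C1′=C2′ alkene without hydrogenolysis of the allylic C3–O bond or of the benzyl ethers; no bond at C3 is touched, and the descriptor changes from (S) to (R) only because C4 now outranks the saturated chain.

Step 10
Reactants: 16 (R)-6,8-bis(benzyloxy)-3-[(S)-6-(benzyloxy)undecyl]isochroman-1-one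
Product: 17 (R)-6,8-dihydroxy-3-[(S)-6-hydroxyundecyl]isochroman-1-one
Conditions: H2 (1 atm), Pd/C (10 wt %), EtOAc/MeOH, rt
Reagents that add atoms: none
Why: Catalytic hydrogenolysis should cleave the two aryl benzyl ethers and the secondary alkyl benzyl ether under neutral conditions; the lactone C3–O bond is homobenzylic and no longer allylic, so it stays, and neither stereocentre is involved.

## Compound list

1 | 1,3-bis(benzyloxy)-5-bromobenzene | Brc1cc(OCc2ccccc2)cc(OCc2ccccc2)c1 | starting material
2 | [2,4-bis(benzyloxy)-6-bromobenzylidene]dimethyliminium chloride | C[N+](C)=Cc1c(Br)cc(OCc2ccccc2)cc1OCc1ccccc1.[Cl-] | intermediate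
3 | 2,4-bis(benzyloxy)-6-bromobenzaldehyde | O=Cc1c(Br)cc(OCc2ccccc2)cc1OCc1ccccc1 | intermediate
4 | 2,4-bis(benzyloxy)-6-bromobenzoic acid | OC(=O)c1c(Br)cc(OCc2ccccc2)cc1OCc1ccccc1 | intermediate
5 | rac-2-pentyloxirane | CCCCCC1CO1 | starting material
6 | (S)-2-pentyloxirane | CCCCC[C@H]1CO1 | intermediate
7 | but-3-en-1-ylmagnesium bromide | C=CCC[Mg]Br | starting material
8 | (S)-undec-1-en-6-ol | C=CCCC[C@@H](O)CCCCC | intermediate
9 | (S)-[(undec-1-en-6-yloxy)methyl]benzene | C=CCCC[C@@H](OCc1ccccc1)CCCCC | intermediate
10 | 3-[(S)-4-(benzyloxy)nonyl]-1,2,4-trioxolane (both configurations at the ring carbon) | CCCCC[C@H](OCc1ccccc1)CCCC1OCOO1 | intermediate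
11 | (S)-5-(benzyloxy)decanal | CCCCC[C@H](OCc1ccccc1)CCCC=O | intermediate
12 | allyldiphenylphosphine oxide | C=CCP(=O)(c1ccccc1)c1ccccc1 | starting material
13 | lithium (8S)-8-(benzyloxy)-3-(diphenylphosphoryl)tridec-1-en-4-olate (mixture at C3 and C4) | CCCCC[C@H](OCc1ccccc1)CCCC([O-])C(C=C)P(=O)(c1ccccc1)c1ccccc1.[Li+] | intermediate
14 | (S,E)-8-(benzyloxy)trideca-1,3-diene | C=C/C=C/CCC[C@@H](OCc1ccccc1)CCCCC | intermediate
15 | (S)-6,8-bis(benzyloxy)-3-[(S,E)-6-(benzyloxy)undec-1-en-1-yl]isochroman-1-one | CCCCC[C@H](OCc1ccccc1)CCC/C=C/[C@@H]1Cc2cc(OCc3ccccc3)cc(OCc3ccccc3)c2C(=O)O1 | intermediate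
16 | (R)-6,8-bis(benzyloxy)-3-[(S)-6-(benzyloxy)undecyl]isochroman-1-one | CCCCC[C@H](OCc1ccccc1)CCCCC[C@@H]1Cc2cc(OCc3ccccc3)cc(OCc3ccccc3)c2C(=O)O1 | intermediate
17 | (R)-6,8-dihydroxy-3-[(S)-6-hydroxyundecyl]isochroman-1-one | CCCCC[C@H](O)CCCCC[C@@H]1Cc2cc(O)cc(O)c2C(=O)O1 | target

## Step count and risks

Total step count: 10. Longest linear sequence: 8 steps (steps 3 to 10); the acid branch (steps 1 and 2) joins at step 8.

**Step 8 (key step, new in its enantioselective carboxylate form).**
What may go wrong:
- poor facial discrimination in the aryl insertion;
- erosion of the C3 configuration, because the allylic lactone can be re-ionised by zerovalent palladium;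
- β-hydride elimination of the allyl intermediate before ring closure;
- slow oxidative addition into the electron-rich aryl bromide;
- protodecarboxylation of the ortho-substituted benzoate at elevated temperature.

Fallback (known chemistry; sets out from 6 and 1, returns at 16): commercial hex-5-en-1-ylmagnesium bromide opens 6 under CuI catalysis to give (S)-tridec-12-en-6-ol F1. Benzylation (NaH, BnBr) gives (S)-[(tridec-12-en-6-yloxy)methyl]benzene F2. Epoxidation with mCPBA gives 2-[(S)-6-(benzyloxy)undecyl]oxirane F3 as a mixture of both configurations at the new centre. Hydrolytic kinetic resolution with (R,R)-(salen)Co(OAc) leaves (R)-2-[(S)-6-(benzyloxy)undecyl]oxirane F4. Bromine–lithium exchange on 1 with n-BuLi gives [3,5-bis(benzyloxy)phenyl]lithium F5, which opens F4 at its terminal carbon in the presence of BF3·OEt2 to give (2R,8S)-8-(benzyloxy)-1-[3,5-bis(benzyloxy)phenyl]tridecan-2-ol F6. NBS brominates the ring next to the side chain and para to a benzyloxy group, giving (2R,8S)-8-(benzyloxy)-1-[3,5-bis(benzyloxy)-2-bromophenyl]tridecan-2-ol F7. Carbonylative lactonisation (PdCl2(PPh3)2, CO, K2CO3, DMF, 100 °C) closes ring B and gives 16. Both stereocentres then come from resolved epoxides, at the cost of a longer sequence.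

**Step 7.**
What may go wrong: incomplete (E) selectivity in the elimination, and competing attack through the γ-carbon of the allyl anion. Any (Z)-diene would lower the enantiomeric purity reached in step 8.

Fallback (sets out from 11, returns at 14): Ohira–Bestmann homologation (dimethyl (1-diazo-2-oxopropyl)phosphonate, K2CO3, MeOH) gives (S)-[(undec-1-yn-6-yloxy)methyl]benzene F8. Hydroboration with pinacolborane catalysed by Cp2Zr(H)Cl gives 2-[(S,E)-6-(benzyloxy)undec-1-en-1-yl]-4,4,5,5-tetramethyl-1,3,2-dioxaborolane F9. Suzuki–Miyaura coupling with vinyl bromide (Pd(PPh3)4, aqueous K3PO4, THF) gives 14, with the geometry fixed by syn hydroboration.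

**Step 6.**
What may go wrong: oxidation at the benzylic position of the ether by excess ozone.

Fallback (sets out from 9, returns at 11): dihydroxylation (OsO4 cat., N-methylmorpholine N-oxide, acetone/H2O) gives (6S)-6-(benzyloxy)undecane-1,2-diol F10, and glycol cleavage with NaIO4 gives 11.

**Step 9.**
What may go wrong: slow reduction of the internal alkene, and ionisation or hydrogenolysis of the allylic C3–O bond if the rhodium complex loses its phosphines.

Fallback (sets out from 15, returns at 16, no new compound): metal-free diimide reduction with 2-nitrobenzenesulfonohydrazide and Et3N in CH2Cl2 at rt. Diimide cannot ionise an allylic ester.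

**Step 10.**
What may go wrong: sluggish cleavage of the secondary alkyl benzyl ether after the aryl ethers are gone, and ring saturation on prolonged exposure.

Fallback (sets out from 16, returns at 17, no new compound): Lewis-acid debenzylation with BCl3 and pentamethylbenzene as cation scavenger in CH2Cl2 at −78 °C. BCl3 cleaves benzyl–oxygen bonds at the benzyl carbon, so C6′ is not attacked.

## Further compounds

F1 | step 8 | (S)-tridec-12-en-6-ol | C=CCCCCC[C@@H](O)CCCCC
F2 | step 8 | (S)-[(tridec-12-en-6-yloxy)methyl]benzene | C=CCCCCC[C@@H](OCc1ccccc1)CCCCC
F3 | step 8 | 2-[(S)-6-(benzyloxy)undecyl]oxirane (both configurations at the oxirane carbon) | CCCCC[C@H](OCc1ccccc1)CCCCCC1CO1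
F4 | step 8 | (R)-2-[(S)-6-(benzyloxy)undecyl]oxirane | CCCCC[C@H](OCc1ccccc1)CCCCC[C@@H]1CO1
F5 | step 8 | [3,5-bis(benzyloxy)phenyl]lithium | [Li]c1cc(OCc2ccccc2)cc(OCc2ccccc2)c1
F6 | step 8 | (2R,8S)-8-(benzyloxy)-1-[3,5-bis(benzyloxy)phenyl]tridecan-2-ol | CCCCC[C@H](OCc1ccccc1)CCCCC[C@@H](O)Cc1cc(OCc2ccccc2)cc(OCc2ccccc2)c1
F7 | step 8 | (2R,8S)-8-(benzyloxy)-1-[3,5-bis(benzyloxy)-2-bromophenyl]tridecan-2-ol | CCCCC[C@H](OCc1ccccc1)CCCCC[C@@H](O)Cc1cc(OCc2ccccc2)cc(OCc2ccccc2)c1Br
F8 | step 7 | (S)-[(undec-1-yn-6-yloxy)methyl]benzene | C#CCCC[C@@H](OCc1ccccc1)CCCCC
F9 | step 7 | 2-[(S,E)-6-(benzyloxy)undec-1-en-1-yl]-4,4,5,5-tetramethyl-1,3,2-dioxaborolane | CCCCC[C@H](OCc1ccccc1)CCC/C=C/B1OC(C)(C)C(C)(C)O1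
F10 | step 6 | (6S)-6-(benzyloxy)undecane-1,2-diol | CCCCC[C@H](OCc1ccccc1)CCCC(O)CO
F0 | step 9 | none | none
F0 | step 10 | none | none
A1 | alternative 1 | (2R,8S)-1-(3,5-dimethoxyphenyl)tridec-5-yne-2,8-diol | COc1cc(OC)cc(C[C@H](O)CCC#CC[C@@H](O)CCCCC)c1
A2 | alternative 1 | (S)-2-(3,5-dimethoxybenzyl)oxirane | COc1cc(OC)cc(C[C@H]2CO2)c1
A3 | alternative 1 | 1,3-dilithiopropyne | [Li]CC#C[Li]
A4 | alternative 2 | methyl 2-[(2R,8S)-2,8-bis(tert-butyldimethylsilyloxy)tridecyl]-4,6-bis(trimethylsilyloxy)benzoate | COC(=O)c1c(O[Si](C)(C)C)cc(O[Si](C)(C)C)cc1C[C@H](O[Si](C)(C)C(C)(C)C)CCCCC[C@@H](O[Si](C)(C)C(C)(C)C)CCCCC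
A5 | alternative 2 | 5,5-dimethyl-1,3-bis(trimethylsilyloxy)cyclohexa-1,3-diene | C[Si](C)(C)OC1=CC(O[Si](C)(C)C)=CC(C)(C)C1
A6 | alternative 2 | methyl (5R,11S)-5,11-bis(tert-butyldimethylsilyloxy)hexadec-2-ynoate | COC(=O)C#CC[C@H](O[Si](C)(C)C(C)(C)C)CCCCC[C@@H](O[Si](C)(C)C(C)(C)C)CCCCC
A7 | alternative 3 | 5-[(2R,8S)-2,8-bis(tert-butyldimethylsilyloxy)tridecyl]-7-hydroxy-2,2-dimethyl-4H-benzo[d][1,3]dioxin-4-one | CC1(C)Oc2cc(O)cc(C[C@H](O[Si](C)(C)C(C)(C)C)CCCCC[C@@H](O[Si](C)(C)C(C)(C)C)CCCCC)c2C(=O)O1
A8 | alternative 3 | 6-[(6R,12S)-6,12-bis(tert-butyldimethylsilyloxy)-2,4-dioxoheptadecyl]-2,2-dimethyl-4H-1,3-dioxin-4-one | CC1(C)OC(CC(=O)CC(=O)C[C@H](O[Si](C)(C)C(C)(C)C)CCCCC[C@@H](O[Si](C)(C)C(C)(C)C)CCCCC)=CC(=O)O1
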